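## Structural features

The target is a flavone in which ring A (C4a to C8a, with free hydroxyls on C5 and C7) is fused to the pyranone ring C (O1, C2, C3, C4). Ring B, a para-substituted phenyl whose O4' carries a 3-methylbut-2-enyl (prenyl) group, is attached at C2, and C3 bears a methoxy group. There are no stereocentres, so no neighbouring stereocentres have to be related, and the prenyl double bond ends in two identical methyl groups and has no geometry. The fragile group is the aryl prenyl ether, which acid ionises, HX and electrophilic halogen attack at the alkene, hydrogenation reduces and strong heating sends into Claisen rearrangement. The 5- and 7-hydroxyls are acidic, and strong hydroxide can open the pyranone. The real difficulty is keeping four oxygens in three different states (O3 methylated, O4' prenylated, O5 and O7 free) without a late selective alkylation. The key step exploits the fact that C3 is a single carbon bearing only OMe, lying between the C4 carbonyl (bonded to C4a of ring A) and C2, which is at the carboxylic oxidation level because it is bonded to O1 and ring B, so that C3 can come from a methoxymethylene ylide, C4 from a ring A acyl chloride and C2 from an aryl ester of the ring B acid already sitting on O1.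

## Logic of the disconnections

13 is first traced back to 12. No skeletal bond is cut: the O–H bonds at O5 and O7 are exchanged for O–acyl bonds to the same aroyl group that supplies ring B. The reason is symmetry, since ring A then carries three identical acyloxy groups and the next cut raises no question of which ortho oxygen becomes O1. The forward step must remove two aryl esters without touching the prenyl ether, the O3 methyl ether or the pyranone; K2CO3 in methanol should do this and returns the aroyl groups as 3.

Ring C of 12 is opened by cutting C2=C3 and C3–C4. C3 with its methoxy group becomes the ylide carbon of 10, C4 the acyl chloride carbon of 8, and C2 the carbonyl carbon of an ortho aroyl ester in 8; 11 links the two bond formations. This removes the only ring that has to be built and brings the O3 methyl in ready-made. The forward step must make 10 attack the acyl chloride and not the three aryl esters, and must then make the stabilised ylide 11 olefinate an ester carbonyl.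

10 is the conjugate base of 9, so only a C–H bond is removed. 9 is purchased and 10 is made in the flask of the key step, which costs no separate step. The demand is that no strong base is left over to attack the esters of 8.

8 goes back to 7 by exchanging C–Cl for C–OH. 7 is a stable acid that can be purified, whereas 8 is best made and used at once. The forward chlorination must release neither HCl nor a Lewis acid, because three prenyl ethers are present, and must cope with a carboxyl flanked by two ortho substituents.

The three aryl ester C–O bonds of 7 are cut together, giving one molecule of 5 and three molecules of 6. All three phenols of 5 are treated alike, so no differentiation of ring A oxygens is needed. The forward acylation must proceed next to the free carboxyl of 5: any mixed anhydride must pass on its aroyl group or be hydrolysed selectively, and 5 must not decarboxylate.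

6 is cut at C–Cl to 4, 4 at its carboxyl O–H to 3, and 3 at the O4'–CH2 bond to 1 and 2. This reaches three purchased materials. The forward steps need clean O-alkylation of a phenoxide and acid-free activation of 4, three molecules of which are consumed for every molecule of 5.

## Other disconnections considered

Alternative 1: The cut falls on both bonds joining ring C to ring A, O1–C8a and C4–C4a, so ring A enters as an aryne.
- Forward step: CsF would unmask the aryne from silyl triflate A2. The enolate oxygen of keto ester A3 would add at the aryne carbon remote from the C5 alkoxy group (the future C8a), and the aryl anion left at C4a would attack the methyl ester and close ring C, giving A1.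
- In favour: A3 holds ring B, C2, C3 with its methoxy group and C4 in one piece. The alkoxy group should direct the regiochemistry. Only one ring B unit is consumed, which is better material economy than the chosen plan, where two of three aroyl units are spectators (recoverable as 3).
- Against: the enolate is ambident, and carbon attack on the aryne followed by insertion into the C–C bond is the usual course with keto esters. The aryl anion may be protonated before it cyclises. The silicon-containing acetals of A2 are themselves exposed to CsF. Removing them from A1 to reach 13 needs Bu4NF at elevated temperature or a Lewis acid such as MgBr2, which is harder on the prenyl ether than K2CO3 in methanol.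
- Comparison: on structure the two plans are equal in bringing the O3 methyl in ready-made and in closing ring C by two bond formations in one flask. On mechanism the chosen plan should be easier to steer, since its selectivity question is acyl chloride against aryl ester, whereas the aryne route depends on O- over C-arylation. On step economy, A2 needs desymmetrisation of a symmetric triphenol and A3 a crossed ester condensation from 4, so the count is clearly above five.

Alternative 2: C4 is taken out as carbon monoxide A7 by cutting C4a–C4 and C3–C4. Ring C stays open, and O1–C2 must be made later.
- Forward step: Pd(dba)2 (zerovalent palladium) with Xantphos would insert into the C–I bond of A5, take up A7 to give an aroylpalladium species, and acylate the enolate of A6, giving diketone A4 as its chelated enol.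
- In favour: three simple components, a symmetric A5 with no regiochemical question, catalytic metal, and a single ring B unit. On material economy this is better than the chosen plan.
- Against: the key step closes no ring. A5 is electron-rich and flanked by two bulky silyloxy groups, and direct arylation of the enolate without carbonyl insertion competes. Zerovalent palladium can ionise an aryl prenyl ether to an allyl complex. A7 is a toxic gas. The enolate base may move or strip silyl groups. The endgame needs three desilylations and a cyclodehydration of A4, normally acid-promoted, which is the condition the prenyl ether tolerates least.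
- Comparison: the longest linear sequence would be about equal to that of the chosen plan. The chosen plan forms ring C in the key step itself, and its endgame is a single mild methanolysis to 13. Mechanistically the palladium route has more competing organometallic pathways.

Alternative 3: Ring A is dismantled by cutting C5–C6, C7–C8 and C4a–C5, leaving a preformed pyranone that carries ring B.
- Forward step: irradiation of diazoketone A9 would trigger Wolff rearrangement to a vinylketene whose alkene is the pyranone double bond. Siloxyalkyne A10 would add by (2+2) cycloaddition, and four-electron ring opening, six-electron closure and tautomerisation would give A8.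
- In favour: A8 has O5 free and O7 silylated, so the two ring A oxygens are differentiated, which the chosen plan cannot do. The regiochemistry follows from the polarity of A10. The last step to 13 would be one desilylation with Bu4NF, equal in mildness to the chosen endgame.
- Against: the plan builds the one ring that can be bought cheaply. A9 needs a long synthesis of a 2-aryl-3-methoxypyranone carboxylic acid and hazardous diazo chemistry. Under irradiation the pyranone chromophore can rearrange, and the prenyl alkene can trap the carbene or the ketene.
- Comparison: structurally it is superior only for analogues with unlike groups on O5 and O7, which 13 does not need. Mechanistically a four-event cascade is set against two polar events. In step count it is by far the longest.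

Key step: step 4

Assumption: commercial 5 is a monohydrate and is dried under vacuum at room temperature before step 2; heating is avoided because the acid decarboxylates.

## Route

Step 1
Reactants: 1 methyl 4-hydroxybenzoate; 2 prenyl bromide (1-bromo-3-methylbut-2-ene)
Product: 4 4-(3-methylbut-2-en-1-yloxy)benzoic acid (4-prenyloxybenzoic acid), via methyl 4-prenyloxybenzoate 3 (not isolated)
Conditions: K2CO3, DMF, 20 °C; then aq NaOH, MeOH, 50 °C; then 1 M HCl, 0 °C, to pH 3
Reagents that add atoms: sodium hydroxide, [Na+].[OH-]
Why: Williamson etherification of the phenoxide with a primary allylic bromide gives O-alkylation in DMF, and saponification of the methyl ester follows in the same pot. The prenyl ether is inert to base and should survive the brief, cold acidification to pH 3.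

Step 2
Reactants: 4 4-prenyloxybenzoic acid (3 equiv); 5 2,4,6-trihydroxybenzoic acid (1 equiv)
Product: 7 2,4,6-tris(4-prenyloxybenzoyloxy)benzoic acid, via 4-prenyloxybenzoyl chloride 6 (not isolated)
Conditions: 4 (3.3 equiv), 1-chloro-N,N,2-trimethylprop-1-en-1-amine (3.2 equiv), CH2Cl2, 0 to 20 °C; then 5 (1 equiv), pyridine, DMAP (cat.), 0 to 20 °C; aq NaHCO3, then aq citric acid
Reagents that add atoms: 4-prenyloxybenzoic acid (the second and third equivalents of 4), O=C(O)c1ccc(OCC=C(C)C)cc1.O=C(O)c1ccc(OCC=C(C)C)cc1
Why: The chloroenamine converts each of the three molecules of 4 into 6 without releasing HCl, and nucleophilic catalysis by pyridine and DMAP then places one aroyl group on each of the three phenols of one molecule of 5, as in the classical preparation of O-aroylsalicylic acids. A mixed anhydride at the hindered ring A carboxyl should either hand its unhindered aroyl group to a phenol or be hydrolysed at that unhindered carbonyl in the NaHCO3 quench, so the ring A carboxyl emerges free.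

Step 3
Reactants: 7 2,4,6-tris(4-prenyloxybenzoyloxy)benzoic acid
Product: 8 2,4,6-tris(4-prenyloxybenzoyloxy)benzoyl chloride
Conditions: 1-chloro-N,N,2-trimethylprop-1-en-1-amine (1.1 equiv), CH2Cl2, 0 to 20 °C; evaporate, triturate with dry pentane, use at once
Reagents that add atoms: 1-chloro-N,N,2-trimethylprop-1-en-1-amine, CC(C)=C(Cl)N(C)C
Why: The acid adds to the keteniminium form of the chloroenamine, and chloride displaces N,N,2-trimethylpropanamide from the acyloxyiminium ion. The acid chloride therefore forms under neutral conditions, with no HCl to add to or cleave the three prenyl ethers, and the reagent is known to activate hindered acids.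

Step 4
Reactants: 8 2,4,6-tris(4-prenyloxybenzoyloxy)benzoyl chloride; 9 (methoxymethyl)triphenylphosphonium chloride
Product: 12 3-methoxy-5,7-bis(4-prenyloxybenzoyloxy)-4'-prenyloxyflavone, via methoxymethylenetriphenylphosphorane 10 (not isolated), via acyl(methoxy)methylenephosphorane 11 (not isolated)
Conditions: 9 (2.1 equiv), NaN(SiMe3)2 (2.0 equiv), THF, 0 °C; cannulate slowly into 8 (1 equiv), THF, −78 °C; then 20 °C, then 65 °C
Reagents that add atoms: none
Why: NaN(SiMe3)2 deprotonates 9 to ylide 10, with the base kept in slight deficit so that no amide base remains to attack esters. At −78 °C one equivalent of 10 attacks the acyl chloride carbon of 8 by addition–elimination (bond C3–C4), and the second equivalent removes the now acidic C3 proton, giving stabilised ylide 11 and returning one equivalent of 9. On warming, the ylide carbon of 11 adds to the carbonyl carbon of an ortho aroyl ester in a 6-exo-trig closure (ring atoms C3, C4, C4a, C8a, O1, C2); the betaine collapses to an oxaphosphetane, and cycloreversion expels triphenylphosphine oxide, leaving C2=C3 inside ring C. The closest known reaction type is acylation of phosphorus ylides by O-acylsalicylic acid derivatives followed by intramolecular Wittig olefination of the ester carbonyl, which gives chromones and flavones; the methoxy-substituted ylide is an untried member of that family, but its donor oxygen should raise the nucleophilicity of the acyl ylide carbon and so help the ester olefination. No stereocentre is formed, and the new double bond is endocyclic, so its geometry is fixed. Chemoselectivity for the acyl chloride over the three aryl esters should follow from its far higher electrophilicity compared with electron-rich 4-alkoxybenzoates, supported by the low temperature and by adding 10 into 8 so that free ylide stays scarce. Site selectivity is built into 8: only an ortho ester can reach C3 through a six-membered transition state, and the two ortho esters are equivalent by symmetry, so one flavone should result and the esters on O5 and O7 remain as protecting groups.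

Step 5
Reactants: 12 3-methoxy-5,7-bis(4-prenyloxybenzoyloxy)-4'-prenyloxyflavone
Product: 13 5,7-dihydroxy-3-methoxy-4'-prenyloxyflavone
Conditions: K2CO3 (2.5 equiv), MeOH/THF, 0 to 20 °C; aq NH4Cl
Reagents that add atoms: none
Why: Base-mediated transesterification with methanol cleaves the two aryl esters, which have good aryloxide leaving groups, while the prenyl ether, the O3 methyl ether and the pyranone are inert to K2CO3 at room temperature. The aroyl groups leave as neutral 3, which is easy to separate from the phenolic product and can be returned to step 1.

## Compound list

1 | methyl 4-hydroxybenzoate | COC(=O)c1ccc(O)cc1 | starting material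
2 | prenyl bromide (1-bromo-3-methylbut-2-ene) | CC(C)=CCBr | starting material
3 | methyl 4-(3-methylbut-2-en-1-yloxy)benzoate | COC(=O)c1ccc(OCC=C(C)C)cc1 | intermediate
4 | 4-(3-methylbut-2-en-1-yloxy)benzoic acid | O=C(O)c1ccc(OCC=C(C)C)cc1 | intermediate
5 | 2,4,6-trihydroxybenzoic acid | O=C(O)c1c(O)cc(O)cc1O | starting material
6 | 4-(3-methylbut-2-en-1-yloxy)benzoyl chloride | O=C(Cl)c1ccc(OCC=C(C)C)cc1 | intermediate
7 | 2,4,6-tris(4-prenyloxybenzoyloxy)benzoic acid | O=C(O)c1c(OC(=O)c2ccc(OCC=C(C)C)cc2)cc(OC(=O)c2ccc(OCC=C(C)C)cc2)cc1OC(=O)c1ccc(OCC=C(C)C)cc1 | intermediate
8 | 2,4,6-tris(4-prenyloxybenzoyloxy)benzoyl chloride | O=C(Cl)c1c(OC(=O)c2ccc(OCC=C(C)C)cc2)cc(OC(=O)c2ccc(OCC=C(C)C)cc2)cc1OC(=O)c1ccc(OCC=C(C)C)cc1 | intermediate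
9 | (methoxymethyl)triphenylphosphonium chloride | COC[P+](c1ccccc1)(c1ccccc1)c1ccccc1.[Cl-] | starting material
10 | methoxymethylenetriphenylphosphorane | COC=P(c1ccccc1)(c1ccccc1)c1ccccc1 | intermediate
11 | 2-methoxy-1-[2,4,6-tris(4-prenyloxybenzoyloxy)phenyl]-2-(triphenylphosphoranylidene)ethan-1-one | COC(C(=O)c1c(OC(=O)c2ccc(OCC=C(C)C)cc2)cc(OC(=O)c2ccc(OCC=C(C)C)cc2)cc1OC(=O)c1ccc(OCC=C(C)C)cc1)=P(c1ccccc1)(c1ccccc1)c1ccccc1 | intermediate
12 | 3-methoxy-5,7-bis(4-prenyloxybenzoyloxy)-4'-prenyloxyflavone | COc1c(-c2ccc(OCC=C(C)C)cc2)oc2cc(OC(=O)c3ccc(OCC=C(C)C)cc3)cc(OC(=O)c3ccc(OCC=C(C)C)cc3)c2c1=O | intermediate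
13 | 5,7-dihydroxy-3-methoxy-4'-prenyloxyflavone | COc1c(-c2ccc(OCC=C(C)C)cc2)oc2cc(O)cc(O)c2c1=O | target

## Step count and risk

Total step count: 5. Longest linear sequence: 5 steps (1 → 4 → 7 → 8 → 12 → 13); 5 and 9 enter as purchased materials.

Least certain steps:

**Step 4 (key step).** Two processes are the most likely to fail. The first is attack of ylide 10 on the aryl ester carbonyls in competition with the hindered, doubly ortho-substituted acyl chloride, which would transfer aroyl groups to the ylide and uncover phenoxides. The second is stalling at 11, because a doubly stabilised ylide must form a tetrasubstituted enol-ether double bond on an ester carbonyl; prolonged heating could then favour acyl transfer within 11 over olefination.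

The fallback drops the ylide and takes C3 with its methoxy group from a ketone, using Baker–Venkataraman chemistry. It sets out from 4, activated to 6 exactly as in step 2. Three equivalents of acid chloride 6 acylate the three phenols of 2-methoxy-1-(2,4,6-trihydroxyphenyl)ethan-1-one F1 (pyridine, DMAP) to give 2-methoxy-1-[2,4,6-tris(4-prenyloxybenzoyloxy)phenyl]ethan-1-one F2. DBU in pyridine at 60 to 80 °C should move one ortho aroyl group from oxygen to the enolate carbon, giving 1-[2-hydroxy-4,6-bis(4-prenyloxybenzoyloxy)phenyl]-2-methoxy-3-(4-prenyloxyphenyl)propane-1,3-dione F3 (racemic at C2 and enolisable). F3 cyclodehydrates in the same pot, or on brief warming in acetic acid buffered with NaOAc, to 12, where the route is rejoined before step 5. Partial loss of the spectator esters on the way would not matter, because step 5 removes them.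

**Step 2.** Acylation next to a free carboxyl can go astray through persistent carboxylic mixed anhydrides and incomplete acylation of the two hydrogen-bonded ortho phenols, leaving a mixture of acids that is hard to separate from surplus 4. Decarboxylation of 5 before its phenols are acylated is a further risk.

The fallback carries the future carboxyl carbon at the aldehyde level. It sets out from 4 (activated as 6, three equivalents) and 2,4,6-trihydroxybenzaldehyde F4. Tris-aroylation in pyridine with DMAP should give the neutral, crystallisable 2,4,6-tris(4-prenyloxybenzoyloxy)benzaldehyde F5. Pinnick oxidation (NaClO2, NaH2PO4, large excess of 2-methyl-2-butene, tert-butanol/THF/water) then gives 7, where the route is rejoined, at the cost of one extra step. The scavenger alkene, present in excess and more nucleophilic than the oxygen-deactivated prenyl double bonds, should take up the hypochlorous acid.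

**Step 3.** The likely failures are incomplete activation of the doubly ortho-substituted acid, and hydrolysis of the acyl chloride while the amide by-product and surplus reagent are removed. Any reagent carried forward would consume ylide in step 4.

The fallback goes through a silyl ester. It sets out from 7, which is silylated (tert-butyldimethylsilyl chloride, Et3N, DMF) to tert-butyldimethylsilyl 2,4,6-tris(4-prenyloxybenzoyloxy)benzoate F6. Oxalyl chloride with catalytic DMF in CH2Cl2 at 0 °C converts F6 into 8, where the route is rejoined. This known conversion of silyl esters into acid chlorides releases no HCl, and its by-products are volatile, so 8 would be obtained by evaporation alone.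

## Further compounds

F1 | step 4 | 2-methoxy-1-(2,4,6-trihydroxyphenyl)ethan-1-one | COCC(=O)c1c(O)cc(O)cc1O
F2 | step 4 | 2-methoxy-1-[2,4,6-tris(4-prenyloxybenzoyloxy)phenyl]ethan-1-one | COCC(=O)c1c(OC(=O)c2ccc(OCC=C(C)C)cc2)cc(OC(=O)c2ccc(OCC=C(C)C)cc2)cc1OC(=O)c1ccc(OCC=C(C)C)cc1
F3 | step 4 | 1-[2-hydroxy-4,6-bis(4-prenyloxybenzoyloxy)phenyl]-2-methoxy-3-(4-prenyloxyphenyl)propane-1,3-dione (racemic, enolisable) | COC(C(=O)c1ccc(OCC=C(C)C)cc1)C(=O)c1c(O)cc(OC(=O)c2ccc(OCC=C(C)C)cc2)cc1OC(=O)c1ccc(OCC=C(C)C)cc1
F4 | step 2 | 2,4,6-trihydroxybenzaldehyde | O=Cc1c(O)cc(O)cc1O
F5 | step 2 | 2,4,6-tris(4-prenyloxybenzoyloxy)benzaldehyde | O=Cc1c(OC(=O)c2ccc(OCC=C(C)C)cc2)cc(OC(=O)c2ccc(OCC=C(C)C)cc2)cc1OC(=O)c1ccc(OCC=C(C)C)cc1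
F6 | step 3 | tert-butyldimethylsilyl 2,4,6-tris(4-prenyloxybenzoyloxy)benzoate | CC(C)(C)[Si](C)(C)OC(=O)c1c(OC(=O)c2ccc(OCC=C(C)C)cc2)cc(OC(=O)c2ccc(OCC=C(C)C)cc2)cc1OC(=O)c1ccc(OCC=C(C)C)cc1
A1 | alternative 1 | 3-methoxy-4'-prenyloxy-5,7-bis[(2-trimethylsilylethoxy)methoxy]flavone | COc1c(-c2ccc(OCC=C(C)C)cc2)oc2cc(OCOCC[Si](C)(C)C)cc(OCOCC[Si](C)(C)C)c2c1=O
A2 | alternative 1 | 3,5-bis[(2-trimethylsilylethoxy)methoxy]-2-(trimethylsilyl)phenyl trifluoromethanesulfonate | C[Si](C)(C)CCOCOc1cc(OCOCC[Si](C)(C)C)c([Si](C)(C)C)c(OS(=O)(=O)C(F)(F)F)c1
A3 | alternative 1 | methyl 2-methoxy-3-oxo-3-(4-prenyloxyphenyl)propanoate (racemic, enolisable) | COC(=O)C(OC)C(=O)c1ccc(OCC=C(C)C)cc1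
A4 | alternative 2 | 2-methoxy-1-(4-prenyloxyphenyl)-3-[2,4,6-tris(tert-butyldimethylsilyloxy)phenyl]propane-1,3-dione, hydrogen-bonded enol | CO/C(C(=O)c1c(O[Si](C)(C)C(C)(C)C)cc(O[Si](C)(C)C(C)(C)C)cc1O[Si](C)(C)C(C)(C)C)=C(/O)c1ccc(OCC=C(C)C)cc1
A5 | alternative 2 | 2-iodo-1,3,5-tris(tert-butyldimethylsilyloxy)benzene | CC(C)(C)[Si](C)(C)Oc1cc(O[Si](C)(C)C(C)(C)C)c(I)c(O[Si](C)(C)C(C)(C)C)c1
A6 | alternative 2 | 2-methoxy-1-(4-prenyloxyphenyl)ethan-1-one | COCC(=O)c1ccc(OCC=C(C)C)cc1
A7 | alternative 2 | carbon monoxide | [C-]#[O+]
A8 | alternative 3 | 5-hydroxy-3-methoxy-4'-prenyloxy-7-(triisopropylsilyloxy)flavone | COc1c(-c2ccc(OCC=C(C)C)cc2)oc2cc(O[Si](C(C)C)(C(C)C)C(C)C)cc(O)c2c1=O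
A9 | alternative 3 | 6-(2-diazoacetyl)-3-methoxy-2-(4-prenyloxyphenyl)-4H-pyran-4-one | COc1c(-c2ccc(OCC=C(C)C)cc2)oc(C(=O)C=[N+]=[N-])cc1=O
A10 | alternative 3 | (ethynyloxy)triisopropylsilane | C#CO[Si](C(C)C)(C(C)C)C(C)C
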